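Read at 50 h, we count the chains as they stand then, so here is the quick number you asked for, with the clock kept in it.

common to all: free monomer 0.10 M; transfer agent 1.00 mM; initiator 2.6 mM; time 50 h

|  | protic impurity |
|---|---|
| gamma | 0.0100 M |
| eta | 0.0300 M |

    free monomer + initiator → living end + monomer in chains (k1 = 16.3 M⁻¹ h⁻¹)
    free monomer + living end → monomer in chains + living end, rate k2*[living end]*[free monomer] (k2 = 28.4 M⁻¹ h⁻¹)
    living end + transfer agent → dead chain (k3 = 264 M⁻¹ h⁻¹)
    protic impurity + free monomer → quenched substrate (k4 = 5.79 M⁻¹ h⁻¹)

- the average divides the monomer in chains by the number of chains begun, living and dead together
- run time (gamma): 50 h

* which of the two ends with the longer chains by the average number of monomer units in a chain (chains begun, living or dead) ("neither" if they lie within 10%) (gamma / eta / neither)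
* average number of monomer units in a chain (chains begun, living or dead) at the end, gamma
* average number of monomer units in a chain (chains begun, living or dead) at the end, eta

Our first round ignores the clock. With the partners as charged, the initiator has a half-life of 0.425 h, and in gamma the protic impurity has one of 1.2 h and living ends one of 2.6 h against the transfer agent. These are all short beside the reading, so we treat those steps as over early. That gives 2.6 mM of chains begun in gamma and in eta, of which the transfer agent stops 1.00 mM, leaving 1.60 mM living. Free monomer less the impurity's charge, divided by the chains begun, gives a full-use length of 34.6 units in gamma and 26.9 in eta.

The second round puts that answer back, since a full-use length assumes the free monomer is used up by the reading. Our growth constant is 0.0454 h⁻¹, the rate constant of step 2 times the living ends that outlast the transfer agent, a pseudo-first-order constant for free monomer. It gives a half-life of 15.3 h, so by 50 h we put the share of that monomer reaching chains at 89.7%. The full-use lengths times that share give 31.0 for gamma and 24.1 for eta, and the longer chains go to gamma.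

Your hunch, the forecast, says gamma, with 31.3 (29.5 to 33) for gamma and 24.5 (22.5 to 26) for eta. It rests in part on the charge of protic impurity: “The impurity removes nearly its full charge of monomer”. Our two lengths stand a little below its two point values.

The flasks give gamma, with 31.3 for gamma and 24.5 for eta, so the forecast held. In eta, the half-life of free monomer by step 2 stood at 15 h after 11.7 h, beside our 15.3 h from the growth constant. Now take eta read at 20 h, with every charge the same. The growth constant puts the share at 59.7%, and so the length at 16.1. That flask gives 17.2, with 44.8% of the charged free monomer in chains and 25.3% still free.

(All constants were drawn at random within sensible limits; the rest is arithmetic.)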